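**Plan**

- Retrosynthesis: the side-chain C–Br is traced back to the (R)-carbinol (inversion), and the ring is cut at C3–C4 and C1–C6 (ring numbering: C1 = CHOAc, C2 = alkene carbon bearing the side chain, C3 = vinylic CH, C4 = CMe2, C5 = CHBr, C6 = CH2). This gives an α-substituted acrolein (C1–C3 plus side chain) and a 1,1-dimethylallyl boronate (C4–C6 plus both methyls).
- Enabling feature: the C6H2–C5HBr–C4Me2 triad is a dimethylallyl unit lying between the carbinol carbon C1 and the vinylic C3–H. It can react first as an allyl nucleophile through C6 toward the aldehyde carbon C1, and then, as a bromonium ion, as an electrophile at its tertiary carbon C4 toward the alkene terminus C3.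
- Forward: (R)-chlorohydrin ester → silyl ether → aldehyde → α-methylene aldehyde; prenol → carbonate → tertiary allylboronate; in one flask, allyl transfer (C1–C6) then bromonium π-cyclisation (C3–C4) closes the only ring; then acetylation, desilylation and Appel bromination.
- Stereochemistry: the side-chain center comes from commercial ethyl (R)-4-chloro-3-hydroxybutanoate and is inverted to S in the last step; C1 is set by the chiral phosphoric acid in the allyl transfer; C5 is set relative to C1 by the chair-like cyclisation (1,5-cis, bromine equatorial).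

Key step: step 6

Remark on the chemistry: the (R)-phosphoric acid is assumed to deliver the allyl group to the Re face of the α-substituted acrolein, as it does with aryl and α,β-unsaturated aldehydes. (TBS = tert-butyldimethylsilyl; Bpin = 4,4,5,5-tetramethyl-1,3,2-dioxaborolan-2-yl.)

**Route**

Step 1
Reactants: 1 ethyl (3R)-4-chloro-3-hydroxybutanoate
Product: 2 ethyl (3R)-3-[(tert-butyldimethylsilyl)oxy]-4-chlorobutanoate
Conditions: TBSCl, imidazole, DMF, rt
Reagents that add atoms: tert-butyldimethylsilyl chloride, CC(C)(C)[Si](C)(C)Cl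
Why: Imidazole-promoted silylation of the secondary hydroxyl should leave the stereocenter, the ester and the primary chloride untouched and masks the chlorohydrin oxygen for the later stages.

Step 2
Reactants: 2 ethyl (3R)-3-[(tert-butyldimethylsilyl)oxy]-4-chlorobutanoate
Product: 3 (3R)-3-[(tert-butyldimethylsilyl)oxy]-4-chlorobutanal
Conditions: iBu2AlH, CH2Cl2, −78 °C; aq. potassium sodium tartrate
Reagents that add atoms: none
Why: Partial reduction of the ester with iBu2AlH at low temperature should stop at the aldehyde because the tetrahedral aluminium hemiacetal survives until work-up, and the β-silyloxy stereocenter is not involved.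

Step 3
Reactants: 3 (3R)-3-[(tert-butyldimethylsilyl)oxy]-4-chlorobutanal
Product: 5 2-[(1R)-1-[(tert-butyldimethylsilyl)oxy]-2-chloroethyl]prop-2-enal, via Mannich base 4 (not isolated)
Conditions: CH2=NMe2+ I− (Eschenmoser's salt), Et3N, CH2Cl2, rt
Reagents that add atoms: dimethyl(methylidene)ammonium iodide, C=[N+](C)C.[I-]
Why: Mannich reaction of the aldehyde enol with the iminium salt followed by loss of dimethylamine (α-methylenation of an aldehyde) should give the 2-substituted acrolein, and the silyloxy stereocenter is not epimerisable under these conditions.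

Step 4
Reactants: 6 3-methylbut-2-en-1-ol
Product: 7 methyl 3-methylbut-2-en-1-yl carbonate
Conditions: ClCO2Me, pyridine, CH2Cl2, 0 °C
Reagents that add atoms: methyl chloroformate, COC(Cl)=O
Why: Acylation of the primary allylic alcohol with the chloroformate gives the carbonate leaving group needed for copper-catalysed allylic substitution.

Step 5
Reactants: 7 methyl 3-methylbut-2-en-1-yl carbonate
Product: 8 4,4,5,5-tetramethyl-2-(2-methylbut-3-en-2-yl)-1,3,2-dioxaborolane
Conditions: B2pin2, CuCl (5 mol%), 1,3-dimesitylimidazolinium chloride (5 mol%), NaOtBu (20 mol%), THF, rt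
Reagents that add atoms: bis(pinacolato)diboron, CC1(C)OB(OC1(C)C)B1OC(C)(C)C(C)(C)O1
Why: Copper-catalysed allylic boryl substitution (formal SN2′: borylcupration then β-elimination of the carbonate) places boron on the γ-carbon, here the dimethyl-substituted terminus, so the tertiary allylboronate with a terminal vinyl group should form.

Step 6
Reactants: 5 2-[(1R)-1-[(tert-butyldimethylsilyl)oxy]-2-chloroethyl]prop-2-enal; 8 4,4,5,5-tetramethyl-2-(2-methylbut-3-en-2-yl)-1,3,2-dioxaborolane
Product: 11 (1R,5S)-5-bromo-2-[(1R)-1-[(tert-butyldimethylsilyl)oxy]-2-chloroethyl]-4,4-dimethylcyclohex-2-en-1-ol, via homoallyl borate 9 (not isolated), via bromocyclohexenyl borate 10 (not isolated)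
Conditions: (R)-3,3′-bis(2,4,6-triisopropylphenyl)-1,1′-binaphthyl-2,2′-diyl hydrogen phosphate (5 mol%), 4 Å MS, toluene, −30 °C → rt; then MeNO2, Et2SBr·SbCl5Br (1.1 equiv), −25 °C, 10 min; aq. NaHCO3/Na2SO3
Reagents that add atoms: bromodiethylsulfonium bromopentachloroantimonate, CC[S+](Br)CC.Cl[Sb-](Cl)(Cl)(Cl)(Cl)Br
Why: The phosphoric acid brings boronate 8 and the aldehyde into a closed six-membered chair transition state in which the unsubstituted allyl terminus bonds to the carbonyl carbon (C1–C6 of the target ring) and boron ends on oxygen, which unveils the Me2C=CH alkene of borate 9; Et2SBr·SbCl5Br then brominates this most electron-rich alkene, the 1,1-disubstituted alkene opens the bromonium ion at its tertiary carbon (C3–C4), and the ring cation loses the C3 proton that is aligned with its empty orbital. The closest known reaction types are the chiral-phosphoric-acid-catalysed allylboration of aldehydes and the bromonium-initiated cation–olefin cyclisation of 1,5-dienes with this sulfonium reagent, here run in sequence in one flask. The six-membered ring closes in a chair-like 6-endo cation–olefin mode in which both bromonium carbons and both carbons of the attacking alkene become ring atoms. C1 is set by the catalyst (Re-face allyl transfer, expected to override the modest bias of the silyloxy stereocenter), and C5 is set relative to C1 by the chair, with bromine equatorial and the bulky borate oxygen equatorial in the plane of the attacking alkene so that its C–O bond does not withdraw from the developing cation, which should give the 1,5-cis isomer. The step needs linear allyl transfer, which the allylboration mechanism guarantees, Markovnikov opening at the tertiary carbon, which the gem-dimethyl group secures, and carbon instead of oxygen capture of the bromonium ion, which the temporary O–B bond secures by tying up the lone pairs of the new oxygen until aqueous work-up cleaves it.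

Step 7
Reactants: 11 (1R,5S)-5-bromo-2-[(1R)-1-[(tert-butyldimethylsilyl)oxy]-2-chloroethyl]-4,4-dimethylcyclohex-2-en-1-ol
Product: 12 (1R,5S)-5-bromo-2-[(1R)-1-[(tert-butyldimethylsilyl)oxy]-2-chloroethyl]-4,4-dimethylcyclohex-2-en-1-yl acetate
Conditions: Ac2O, pyridine, DMAP (cat.), CH2Cl2, 0 °C → rt
Reagents that add atoms: acetic anhydride, CC(=O)OC(C)=O
Why: DMAP-catalysed acylation of the secondary allylic alcohol installs the acetate of the target with retention at C1.

Step 8
Reactants: 12 (1R,5S)-5-bromo-2-[(1R)-1-[(tert-butyldimethylsilyl)oxy]-2-chloroethyl]-4,4-dimethylcyclohex-2-en-1-yl acetate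
Product: 13 (1R,5S)-5-bromo-2-[(1R)-2-chloro-1-hydroxyethyl]-4,4-dimethylcyclohex-2-en-1-yl acetate
Conditions: HF·pyridine, pyridine, THF, 0 °C → rt
Reagents that add atoms: none
Why: Fluoride-mediated desilylation under mildly acidic conditions should free the side-chain carbinol without closing the chlorohydrin to an epoxide or moving the acetyl group, as a basic fluoride source might.

Step 9
Reactants: 13 (1R,5S)-5-bromo-2-[(1R)-2-chloro-1-hydroxyethyl]-4,4-dimethylcyclohex-2-en-1-yl acetate
Product: 14 (1R,5S)-5-bromo-2-[(1S)-1-bromo-2-chloroethyl]-4,4-dimethylcyclohex-2-en-1-yl acetate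
Conditions: CBr4, PPh3, CH2Cl2, 0 °C
Reagents that add atoms: carbon tetrabromide, BrC(Br)(Br)Br
Why: Appel bromination should convert the (R)-carbinol into the (S)-bromide by SN2 displacement of the oxyphosphonium group with inversion, the SN2′ path being blocked by the neopentylic C3 and ionisation being disfavoured by the adjacent chloromethyl group.

**Compound list**

1 | ethyl (3R)-4-chloro-3-hydroxybutanoate | CCOC(=O)C[C@@H](O)CCl | starting material
2 | ethyl (3R)-3-[(tert-butyldimethylsilyl)oxy]-4-chlorobutanoate | CCOC(=O)C[C@@H](O[Si](C)(C)C(C)(C)C)CCl | intermediate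
3 | (3R)-3-[(tert-butyldimethylsilyl)oxy]-4-chlorobutanal | O=CC[C@@H](O[Si](C)(C)C(C)(C)C)CCl | intermediate
4 | (3R)-3-[(tert-butyldimethylsilyl)oxy]-4-chloro-2-[(dimethylamino)methyl]butanal (Mannich base, both C2 epimers) | O=CC(CN(C)C)[C@@H](O[Si](C)(C)C(C)(C)C)CCl | intermediate
5 | 2-[(1R)-1-[(tert-butyldimethylsilyl)oxy]-2-chloroethyl]prop-2-enal | C=C(C=O)[C@@H](O[Si](C)(C)C(C)(C)C)CCl | intermediate
6 | 3-methylbut-2-en-1-ol | CC(C)=CCO | starting material
7 | methyl 3-methylbut-2-en-1-yl carbonate | COC(=O)OCC=C(C)C | intermediate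
8 | 4,4,5,5-tetramethyl-2-(2-methylbut-3-en-2-yl)-1,3,2-dioxaborolane | C=CC(C)(C)B1OC(C)(C)C(C)(C)O1 | intermediate
9 | 2-{[(2R,4R)-2-[(tert-butyldimethylsilyl)oxy]-1-chloro-7-methyl-3-methylideneoct-6-en-4-yl]oxy}-4,4,5,5-tetramethyl-1,3,2-dioxaborolane (homoallyl borate) | CC(C)=CC[C@@H](OB1OC(C)(C)C(C)(C)O1)C(=C)[C@@H](O[Si](C)(C)C(C)(C)C)CCl | intermediate
10 | 2-{[(1R,5S)-5-bromo-2-[(1R)-1-[(tert-butyldimethylsilyl)oxy]-2-chloroethyl]-4,4-dimethylcyclohex-2-en-1-yl]oxy}-4,4,5,5-tetramethyl-1,3,2-dioxaborolane (bromocyclohexenyl borate) | CC1(C)OB(O[C@@H]2C[C@H](Br)C(C)(C)C=C2[C@@H](O[Si](C)(C)C(C)(C)C)CCl)OC1(C)C | intermediate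
11 | (1R,5S)-5-bromo-2-[(1R)-1-[(tert-butyldimethylsilyl)oxy]-2-chloroethyl]-4,4-dimethylcyclohex-2-en-1-ol | O[C@@H]1C[C@H](Br)C(C)(C)C=C1[C@@H](O[Si](C)(C)C(C)(C)C)CCl | intermediate
12 | (1R,5S)-5-bromo-2-[(1R)-1-[(tert-butyldimethylsilyl)oxy]-2-chloroethyl]-4,4-dimethylcyclohex-2-en-1-yl acetate | CC(=O)O[C@@H]1C[C@H](Br)C(C)(C)C=C1[C@@H](O[Si](C)(C)C(C)(C)C)CCl | intermediate
13 | (1R,5S)-5-bromo-2-[(1R)-2-chloro-1-hydroxyethyl]-4,4-dimethylcyclohex-2-en-1-yl acetate | CC(=O)O[C@@H]1C[C@H](Br)C(C)(C)C=C1[C@@H](O)CCl | intermediate
14 | (1R,5S)-5-bromo-2-[(1S)-1-bromo-2-chloroethyl]-4,4-dimethylcyclohex-2-en-1-yl acetate | CC(=O)O[C@@H]1C[C@H](Br)C(C)(C)C=C1[C@H](Br)CCl | target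

**Count**

Total steps: 9. Longest linear sequence: 7 (steps 1, 2, 3, 6, 7, 8, 9); steps 4 and 5 make the second fragment.

**Steps most likely to fail**

Step 6. The bromonium ion may be intercepted by the borate oxygen (bromoetherification) instead of the alkene, the electron-poor 1,1-disubstituted alkene may attack too slowly, or facial control in the ring closure may be incomplete. The fallback sets out from 5 and 8 and returns at 12. The allyl transfer is run alone with the same catalyst and borate 9 is hydrolysed at work-up to the homoallylic alcohol (2R,4R)-2-[(tert-butyldimethylsilyl)oxy]-1-chloro-7-methyl-3-methylideneoct-6-en-4-ol F1. Acetylation (Ac2O, pyridine, DMAP) gives (2R,4R)-2-[(tert-butyldimethylsilyl)oxy]-1-chloro-7-methyl-3-methylideneoct-6-en-4-yl acetate F2, whose ester oxygen cannot close onto the alkene. Hg(O2CCF3)2 in MeNO2 at 0 °C, then aqueous NaCl, should effect a reversible, thermodynamically controlled mercuricyclisation to the equatorial organomercurial chloro[(1S,5R)-5-acetoxy-4-[(1R)-1-[(tert-butyldimethylsilyl)oxy]-2-chloroethyl]-2,2-dimethylcyclohex-3-en-1-yl]mercury F3. Br2 and LiBr in pyridine under oxygen should then replace mercury by bromine with retention to give 12.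

Step 9. The allylic oxyphosphonium ion may ionise, be attacked in the SN2′ sense, or be displaced internally by the neighbouring acetate, any of which erodes the configuration of the side-chain center. The fallback sets out from 13 and returns at 14. MsCl and Et3N in CH2Cl2 at −20 °C give the isolable sulfonate (1R,5S)-5-bromo-2-[(1R)-2-chloro-1-(methanesulfonyloxy)ethyl]-4,4-dimethylcyclohex-2-en-1-yl acetate F4. LiBr in acetone then displaces it by a bimolecular reaction with free bromide and inversion, without a phosphonium intermediate.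

Step 8. After desilylation the acetyl group may shift from the ring oxygen to the nearby side-chain hydroxyl, and the liberated chlorohydrin may close to an epoxide if the medium becomes basic. The fallback sets out from 12 and returns at 14. The silyl ether is converted directly into the bromide with Ph3PBr2 in CH2Cl2 (silyl ether to alkyl bromide with inversion), so the free hydroxy acetate 13 is never formed; this fallback makes no new compound (F0).

**Further compounds**

F1 | step 6 | (2R,4R)-2-[(tert-butyldimethylsilyl)oxy]-1-chloro-7-methyl-3-methylideneoct-6-en-4-ol | CC(C)=CC[C@@H](O)C(=C)[C@@H](O[Si](C)(C)C(C)(C)C)CCl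
F2 | step 6 | (2R,4R)-2-[(tert-butyldimethylsilyl)oxy]-1-chloro-7-methyl-3-methylideneoct-6-en-4-yl acetate | CC(C)=CC[C@@H](OC(C)=O)C(=C)[C@@H](O[Si](C)(C)C(C)(C)C)CCl
F3 | step 6 | chloro[(1S,5R)-5-acetoxy-4-[(1R)-1-[(tert-butyldimethylsilyl)oxy]-2-chloroethyl]-2,2-dimethylcyclohex-3-en-1-yl]mercury | CC(=O)O[C@@H]1C[C@H]([Hg]Cl)C(C)(C)C=C1[C@@H](O[Si](C)(C)C(C)(C)C)CCl
F4 | step 9 | (1R,5S)-5-bromo-2-[(1R)-2-chloro-1-(methanesulfonyloxy)ethyl]-4,4-dimethylcyclohex-2-en-1-yl acetate | CC(=O)O[C@@H]1C[C@H](Br)C(C)(C)C=C1[C@@H](OS(C)(=O)=O)CCl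
F0 | step 8 | none | none
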